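**Retrosynthetic overview**
- The target is two identical 2,3-cis flavan units joined C4→C6. The interflavan bond and both O1–C2 bonds are disconnected together, back to two molecules of one acyclic cis-epoxy alcohol (ring A ortho-phenol masked as a silyl ether, all other phenols as benzyl ethers).
- Ring order: the two aromatic rings of each half come from the starting aldehydes. Both heterocyclic rings C close in one pot (phenoxide opens the cis-epoxide, 6-endo), and the same pot then joins the two flavan-3,4-diols (acid ionisation at C4, capture by C6).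
- cis-Epoxy alcohol ⇐ hydroxyl-directed epoxidation of a Z-allylic alcohol ⇐ alkyne semihydrogenation ⇐ enantioselective alkynylation of a ring A aldehyde with a ring B arylacetylene (the only external source of chirality).
- Last step: hydrogenolysis of eight benzyl ethers.

Assumption: the SMILES is read as upper unit (2R,3R,4S) with 4β-aryl, lower unit (2R,3R,4S) with 4β-OH, linked C4→C6, i.e. epimesquitol-(4β→6)-epimesquitol-4β-ol.

**Step 1**
Reactants: 1 2,3,4-trihydroxybenzaldehyde
Product: 2 3,4-bis(benzyloxy)-2-hydroxybenzaldehyde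
Conditions: BnBr (2.05 equiv), K2CO3 (2.1 equiv), DMF, 0 → 23 °C
Reagents that add atoms: benzyl bromide, BrCc1ccccc1
Why: Williamson etherification that spares the 2-OH because it is hydrogen-bonded to the formyl group and is therefore the least nucleophilic phenol; no stereocentre is formed.

**Step 2**
Reactants: 2 3,4-bis(benzyloxy)-2-hydroxybenzaldehyde
Product: 3 3,4-bis(benzyloxy)-2-[(triisopropylsilyl)oxy]benzaldehyde
Conditions: TIPSOTf (1.2 equiv), 2,6-lutidine (2 equiv), CH2Cl2, 0 °C
Reagents that add atoms: triisopropylsilyl trifluoromethanesulfonate, CC(C)[Si](C(C)C)(C(C)C)OS(=O)(=O)C(F)(F)F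
Why: Silylation of the remaining hindered phenol gives a fluoride-labile mask that survives the organozinc, hydrogenation and peracid steps and is too bulky to migrate to a neighbouring alkoxide; no stereocentre is formed.

**Step 3**
Reactants: 4 3,4-bis(benzyloxy)benzaldehyde
Product: 5 1,2-bis(benzyloxy)-4-ethynylbenzene
Conditions: Ohira–Bestmann reagent (1.2 equiv), K2CO3, MeOH/THF, 23 °C
Reagents that add atoms: dimethyl (1-diazo-2-oxopropyl)phosphonate, COP(=O)(OC)C(=[N+]=[N-])C(C)=O
Why: Seyferth–Gilbert homologation in the Ohira–Bestmann version turns the aldehyde into the terminal alkyne under mild base that benzyl ethers tolerate; no stereocentre is formed.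

**Step 4**
Reactants: 3 3,4-bis(benzyloxy)-2-[(triisopropylsilyl)oxy]benzaldehyde; 5 1,2-bis(benzyloxy)-4-ethynylbenzene
Product: 7 (1R)-1-{3,4-bis(benzyloxy)-2-[(triisopropylsilyl)oxy]phenyl}-3-[3,4-bis(benzyloxy)phenyl]prop-2-yn-1-ol, via alkynyl(ethyl)zinc 6 (not isolated)
Conditions: 5 (2 equiv), Et2Zn (2 equiv), toluene, reflux, 1 h; then (R)-BINOL (20 mol %), Ti(OiPr)4 (50 mol %), Et2O, 23 °C; then 3, 23 °C; aq NH4Cl
Reagents that add atoms: none
Why: Catalytic enantioselective alkynylzinc addition to an aromatic aldehyde under (R)-BINOL/Ti(OiPr)4 control, the alkynyl group adding to the Re face to give the (R)-carbinol that becomes C4 of both halves (the ligand antipode would give the enantiomer).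

**Step 5**
Reactants: 7 (1R)-propargylic alcohol
Product: 8 (1R,2Z)-1-{3,4-bis(benzyloxy)-2-[(triisopropylsilyl)oxy]phenyl}-3-[3,4-bis(benzyloxy)phenyl]prop-2-en-1-ol
Conditions: H2 (1 atm, 1 equiv uptake), Pd/CaCO3 poisoned with Pb(OAc)2, quinoline, EtOAc, 23 °C; Et3N-washed silica
Reagents that add atoms: none
Why: Syn delivery of one equivalent of hydrogen on poisoned palladium (Lindlar-type semihydrogenation) gives the Z-alkene, the geometry that later becomes the 2,3-cis ring, while benzyl and silyl ethers and the carbinol stereocentre are untouched.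

**Step 6**
Reactants: 8 (1R,2Z)-allylic alcohol
Product: 9 (S)-{3,4-bis(benzyloxy)-2-[(triisopropylsilyl)oxy]phenyl}{(2R,3S)-3-[3,4-bis(benzyloxy)phenyl]oxiran-2-yl}methanol
Conditions: mCPBA (1.2 equiv), NaHCO3 (3 equiv), CH2Cl2, −20 → 0 °C; Et3N-washed silica
Reagents that add atoms: 3-chloroperoxybenzoic acid, OOC(=O)c1cccc(Cl)c1
Why: Henbest-type hydroxyl-directed peracid epoxidation in which A(1,3) strain of the Z-allylic alcohol holds the carbinol H in the alkene plane, so the OH-bound peracid delivers oxygen to one face only and gives the threo cis-epoxide, setting the future C3 (R) and the pre-inversion C2 (S) from the carbinol.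

**Step 7**
Reactants: 9 silyl-masked cis-epoxy alcohol (2 molecules)
Product: 12 octa-O-benzyl ether of the target, via free-phenol epoxy alcohol 10 (not isolated), via tetra-O-benzyl isomelacacidin 11 (not isolated)
Conditions: TBAF (1.05 equiv), THF, −20 → 23 °C; evaporate; CH2Cl2 (0.3 M), TFA (10 equiv), −10 → 0 °C, aq NaHCO3 quench at about half conversion of 11; recovered 11 is resubmitted to the acid stage
Reagents that add atoms: none
Why: Proposed new method: fluoride frees the ring A phenoxide, which opens the cis-epoxide at the benzylic carbon in a 6-endo SN2 step with inversion to give the 2,3-cis ring C with C2 = R (closest known reaction: cyclisation of 2'-hydroxychalcone epoxides to dihydroflavonols), and acid then ionises the C4–OH of one flavan-3,4-diol to the 7-alkoxy-stabilised flavan-4-yl cation, which C6 of a second molecule (ortho to 7-O, para to O1) captures anti to the axial 3-OH to set the upper 4β-aryl centre while the lower unit keeps its 4β-OH (closest known reaction: acid-catalysed self-condensation of leucoanthocyanidins).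

**Step 8**
Reactants: 12 octa-O-benzyl ether of the target
Product: 13 epimesquitol-(4β→6)-epimesquitol-4β-ol (target)
Conditions: H2 (1 atm), Pd(OH)2/C, THF/MeOH (1:1), 23 °C, 2 h, neutral medium
Reagents that add atoms: none
Why: Hydrogenolysis of the eight aryl benzyl ethers on palladium under neutral conditions, which should leave the benzylic C4–OH, the C2–O1 bonds and the interflavan bond intact and touches no stereocentre.

**Compound list**
1 | 2,3,4-trihydroxybenzaldehyde | O=Cc1ccc(O)c(O)c1O | starting material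
2 | 3,4-bis(benzyloxy)-2-hydroxybenzaldehyde | O=Cc1ccc(OCc2ccccc2)c(OCc2ccccc2)c1O | intermediate
3 | 3,4-bis(benzyloxy)-2-[(triisopropylsilyl)oxy]benzaldehyde | O=Cc1ccc(OCc2ccccc2)c(OCc2ccccc2)c1O[Si](C(C)C)(C(C)C)C(C)C | intermediate
4 | 3,4-bis(benzyloxy)benzaldehyde | O=Cc1ccc(OCc2ccccc2)c(OCc2ccccc2)c1 | starting material
5 | 1,2-bis(benzyloxy)-4-ethynylbenzene | C#Cc1ccc(OCc2ccccc2)c(OCc2ccccc2)c1 | intermediate
6 | {[3,4-bis(benzyloxy)phenyl]ethynyl}(ethyl)zinc | CC[Zn]C#Cc1ccc(OCc2ccccc2)c(OCc2ccccc2)c1 | intermediate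
7 | (1R)-1-{3,4-bis(benzyloxy)-2-[(triisopropylsilyl)oxy]phenyl}-3-[3,4-bis(benzyloxy)phenyl]prop-2-yn-1-ol | O[C@@H](c1ccc(OCc2ccccc2)c(OCc2ccccc2)c1O[Si](C(C)C)(C(C)C)C(C)C)C#Cc1ccc(OCc2ccccc2)c(OCc2ccccc2)c1 | intermediate
8 | (1R,2Z)-1-{3,4-bis(benzyloxy)-2-[(triisopropylsilyl)oxy]phenyl}-3-[3,4-bis(benzyloxy)phenyl]prop-2-en-1-ol | O[C@@H](c1ccc(OCc2ccccc2)c(OCc2ccccc2)c1O[Si](C(C)C)(C(C)C)C(C)C)/C=C\c1ccc(OCc2ccccc2)c(OCc2ccccc2)c1 | intermediate
9 | (S)-{3,4-bis(benzyloxy)-2-[(triisopropylsilyl)oxy]phenyl}{(2R,3S)-3-[3,4-bis(benzyloxy)phenyl]oxiran-2-yl}methanol | O[C@@H](c1ccc(OCc2ccccc2)c(OCc2ccccc2)c1O[Si](C(C)C)(C(C)C)C(C)C)[C@H]1O[C@H]1c1ccc(OCc2ccccc2)c(OCc2ccccc2)c1 | intermediate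
10 | (S)-[3,4-bis(benzyloxy)-2-hydroxyphenyl]{(2R,3S)-3-[3,4-bis(benzyloxy)phenyl]oxiran-2-yl}methanol (present as its tetrabutylammonium phenoxide) | O[C@@H](c1ccc(OCc2ccccc2)c(OCc2ccccc2)c1O)[C@H]1O[C@H]1c1ccc(OCc2ccccc2)c(OCc2ccccc2)c1 | intermediate
11 | (2R,3R,4S)-7,8-bis(benzyloxy)-2-[3,4-bis(benzyloxy)phenyl]chromane-3,4-diol (tetra-O-benzyl isomelacacidin) | c1cc2c(c(OCc3ccccc3)c1OCc3ccccc3)O[C@H](c1ccc(OCc3ccccc3)c(OCc3ccccc3)c1)[C@H](O)[C@H]2O | intermediate
12 | octa-O-benzyl ether of the target (7,8,3',4'-tetra-O-benzyl on each unit; free 3-OH upper, free 3-OH and 4-OH lower; all six stereocentres as in the target) | C(c5ccccc5)Oc1ccc([C@H]2Oc3c(ccc(OCc5ccccc5)c3OCc5ccccc5)[C@H](c3cc4c(c(OCc5ccccc5)c3OCc5ccccc5)O[C@H](c3ccc(OCc5ccccc5)c(OCc5ccccc5)c3)[C@H](O)[C@H]4O)[C@H]2O)cc1OCc5ccccc5 | intermediate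
13 | (2R,3R,4S)-2-(3,4-dihydroxyphenyl)-6-[(2R,3R,4S)-2-(3,4-dihydroxyphenyl)-3,7,8-trihydroxychroman-4-yl]chromane-3,4,7,8-tetrol | Oc1ccc([C@H]2Oc3c(ccc(O)c3O)[C@H](c3cc4c(c(O)c3O)O[C@H](c3ccc(O)c(O)c3)[C@H](O)[C@H]4O)[C@H]2O)cc1O | target

**Step count**
Total: 8 steps. Longest linear sequence: 7 steps (1, 2, 4, 5, 6, 7, 8).

**Steps most likely to fail, with fallbacks**

Step 7. The risks are 5-exo instead of 6-endo opening of the epoxide, condensation beyond the dimer, and a modest yield per pass (a rough estimate is 25–35 % of 12 with recovered 11). The fallback sets out from 9. Only the fluoride stage is run and 11 is isolated. One part of 11 is treated with phenylmethanethiol and AcOH to give the 4β-benzylsulfanyl flavan-3-ol F1 by thiolysis of the C4–OH. AgBF4 is then added to F1 in THF at 0 °C in the presence of 4 equiv of 11. The thiophilic silver salt ionises only F1, so the 4-OH of the nucleophile and of the product is not activated and oligomers are suppressed. The route is rejoined at 12.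

Step 6. The electron-rich cis-epoxide 9 may open or rearrange during its formation or isolation. The fallback sets out from 8. The silyl group is removed first (TBAF, THF) to give the free-phenol Z-allylic alcohol F2. F2 is then epoxidised (mCPBA, NaHCO3, CH2Cl2, −20 °C), so the epoxide is opened in the same flask by the neighbouring phenol and never has to be handled. This gives 11, which is isolated; the route is rejoined at 11, which goes through the acid stage of step 7 to 12.

Step 4. The hindered ortho-silyloxy aldehyde may give low enantiomeric excess. The fallback sets out from 3 and 5. The lithium acetylide of 5 (n-BuLi, THF, −78 °C) adds to 3 to give the racemic propargylic alcohol F3. MnO2 in CH2Cl2 oxidises it to the ynone F4. Asymmetric transfer hydrogenation of F4 in iPrOH with RuCl(p-cymene)[(S,S)-TsDPEN] or its mirror image, whichever delivers hydride to the Si face, gives the (R)-alcohol, and the route is rejoined at 7.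

**Further compounds**
F1 | step 7 | (2R,3S,4S)-4-(benzylsulfanyl)-7,8-bis(benzyloxy)-2-[3,4-bis(benzyloxy)phenyl]chroman-3-ol | c1cc2c(c(OCc3ccccc3)c1OCc3ccccc3)O[C@H](c1ccc(OCc3ccccc3)c(OCc3ccccc3)c1)[C@H](O)[C@H]2SCc1ccccc1
F2 | step 6 | (1R,2Z)-1-[3,4-bis(benzyloxy)-2-hydroxyphenyl]-3-[3,4-bis(benzyloxy)phenyl]prop-2-en-1-ol | O[C@@H](c1ccc(OCc2ccccc2)c(OCc2ccccc2)c1O)/C=C\c1ccc(OCc2ccccc2)c(OCc2ccccc2)c1
F3 | step 4 | rac-1-{3,4-bis(benzyloxy)-2-[(triisopropylsilyl)oxy]phenyl}-3-[3,4-bis(benzyloxy)phenyl]prop-2-yn-1-ol | OC(c1ccc(OCc2ccccc2)c(OCc2ccccc2)c1O[Si](C(C)C)(C(C)C)C(C)C)C#Cc1ccc(OCc2ccccc2)c(OCc2ccccc2)c1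
F4 | step 4 | 1-{3,4-bis(benzyloxy)-2-[(triisopropylsilyl)oxy]phenyl}-3-[3,4-bis(benzyloxy)phenyl]prop-2-yn-1-one | O=C(c1ccc(OCc2ccccc2)c(OCc2ccccc2)c1O[Si](C(C)C)(C(C)C)C(C)C)C#Cc1ccc(OCc2ccccc2)c(OCc2ccccc2)c1
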